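Start from the leftover in Friday's run: coupling partner is the limiting reagent there, so with the whole 0.400 M used the starting material stands at 84.0% of its charge, and what remains to reckon is a small correction, the partner still unused at 88 h.

| flask | starting material | coupling partner | free catalyst | target | time |
|---|---|---|---|---|---|
| Sunday's | 0.500 M | 0.400 M | 0.00500 M |  |  |
| Thursday's | 0.300 M | 0.200 M | 0.00500 M |  |  |
| Wednesday's | 0.500 M | 0.400 M | 0.00750 M |  |  |
| Monday's | 0.500 M | 0.400 M | 0.00500 M | 0.150 M |  |
| Friday's | 2.50 M | 0.400 M | 0.00500 M |  | 88 h |

| run | time / h | [starting material] / M |
|---|---|---|
| Sunday's run | 3.9 | 0.3753 |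
| Sunday's run | 12 | 0.2553 |
| Sunday's run | 23 | 0.1929 |
| Sunday's run | 36 | 0.1638 |
| Sunday's run | 51 | 0.1441 |
| Sunday's run | 69 | 0.1360 |
| Sunday's run | 88 | 0.1275 |
| Thursday's run | 3.9 | 0.2420 |
| Thursday's run | 12 | 0.1877 |
| Thursday's run | 23 | 0.1567 |
| Thursday's run | 36 | 0.1370 |
| Thursday's run | 51 | 0.1228 |
| Thursday's run | 69 | 0.1224 |
| Thursday's run | 88 | 0.1180 |
| Wednesday's run | 3.9 | 0.3010 |
| Wednesday's run | 12 | 0.1806 |
| Wednesday's run | 23 | 0.1341 |
| Wednesday's run | 36 | 0.1171 |
| Wednesday's run | 51 | 0.1067 |
| Wednesday's run | 69 | 0.1102 |
| Wednesday's run | 88 | 0.0998 |
| Monday's run | 3.9 | 0.3743 |
| Monday's run | 12 | 0.2554 |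
| Monday's run | 23 | 0.1886 |
| Monday's run | 36 | 0.1633 |
| Monday's run | 51 | 0.1456 |
| Monday's run | 69 | 0.1366 |
| Monday's run | 88 | 0.1288 |

(each reading ± 0.002 M)

1. how the opening rate goes with [free catalyst] round the charge of the Sunday's run: the exponent of the rate at two percent of starting material gone to target
2. the Thursday's run starts with 0.200 M less of starting material and of coupling partner than the Sunday's run, and with no target. Compared where both hold the same amount of starting material, once fifteen percent of what the Thursday's run was charged with has turned into target, is the Thursday's run faster, slower or alike (within a tenth)?
3. starting material in the Friday's run at 88 h, as a share of the starting material charged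

- Overall: starting material + coupling partner -> target, with free catalyst as catalyst.
- Constant volume, constant temperature.
- Readings of a species count what is bound in complexes too.
- "The second partner" is coupling partner.
- An order is taken over about fifteen percent of the charge, up and down.

Read the correction off Sunday's run, which has the partner and catalyst charges of Friday's. By the overall equation, partner used equals starting material used, so take the last reading, subtract the floor of that run and divide by the partner charge:

(0.1275 M − 0.100 M) / 0.400 M = 6.88%

Call this the unspent share, the coupling partner not yet turned at the last reading as a fraction of its charge. Check it on Monday's run, which was charged with target and gives 7.20%, within the 0.500% that the scatter allows on such a share. Then look at Wednesday's run, which with 0.00750 M of free catalyst ends at 0.0998 M, lower than Sunday's and on its floor of 0.100 M within the scatter, so tie the unspent share to the catalyst charge, which Friday's run has in common with Sunday's. Now carry it over to Friday's run: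

(2.10 M + 6.88% × 0.400 M) / 2.50 M = 85.1%

The weak link is that carrying over, since Friday's run holds far more starting material than Sunday's. Reforge it with Thursday's run, whose different charges leave an unspent share of 9.00%, larger than Sunday's, and which puts Friday's run at 85.4%. The two answers lie 0.30 percentage points apart, as any error in the unspent share reaches Friday's figure scaled by 16.0%, so commit to 85.1%.

The forecast gave an exponent of 2, faster for Thursday's run and 86%, above my figure, on the ground that Friday's run “likely still consumes most of the partner”.

The flask gives an exponent of 1.8, Thursday's run faster at a ratio of 1.3, and 84.8% in Friday's run at 88 h, which lies 0.30 points under my reckoning and 0.80 points over the floor.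

    free catalyst + starting material ⇌ catalyst-substrate complex, settled at all times (4.050 M⁻¹)
    catalyst-substrate complex + coupling partner → target + free catalyst (57.24 M⁻¹ h⁻¹)
    free catalyst + impurity → spent catalyst
    catalyst-substrate complex → spent catalyst + starting material (0.05364 h⁻¹)

Put that result back through the same line and Friday's unspent share comes out at 4.89%, smaller than Sunday's 6.88% and Thursday's 9.00%. Take the ageing of the catalyst from Thursday's run, which reaches the matched amount of starting material before 3.9 h, earlier than Sunday's run at about 12 h. Because catalyst-substrate complex passes into spent catalyst and starting material as the hours go, Thursday's run stands at 1.3 times the rate of Sunday's there, and the same pair of runs without that passing gives 1.0.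

The earlier runs and the new flask are calculated with constants of no real substance.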